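The target is disconnected at the diaryl ether bond O1–C1' and at its five C–Br bonds. Everything rests on ring A: C2 and C4 lie ortho and para to O1, C3 lies para to the C6 methoxy group, and C5, merely ortho to that methoxy group and meta to O1, is the least activated carbon. While O1 is still a free hydroxyl, guaiacol therefore takes up exactly these three bromines in one operation; the precursor is guaiacol itself. The tribromophenol is then O-arylated with 2-fluorobenzaldehyde, the formyl group is exchanged for a hydroxyl by Dakin-type oxidation, and ring B is dibrominated ortho and para to that hydroxyl.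

Key step: step 1

Remark: ring A is numbered as in the target, with C1 bearing the ether oxygen O1 and C6 the methoxy group; ring B is the phenol ring, joined to O1 at C1'. The target has no stereocentre, so no configuration has to be set.

Step 1
Reactants: 1 guaiacol (2-methoxyphenol)
Product: 4 2,3,4-tribromo-6-methoxyphenol, via 4-bromoguaiacol 2 (not isolated), via 4,6-dibromoguaiacol 3 (not isolated)
Conditions: Br2 (3.0 equiv, added dropwise), AcOH, 15 °C to rt
Reagents that add atoms: bromine, BrBr
Why: Three successive electrophilic aromatic brominations of a phenol, the reaction type that turns phenol into 2,4,6-tribromophenol and is known for guaiacol; each bromine adds to give an arenium ion stabilized by an oxygen lone pair, and loss of a proton restores the arene. The first bromine should enter C4, para to the free hydroxyl, the second C2, ortho to it, and the third C3, para to the methoxy group, so every new C–Br bond lies ortho or para to an oxygen donor. No ring is closed and no stereocentre is formed. The selectivity needed is to stop at three bromines and keep C5 free: C5 is only ortho to the methoxy group, meta to the hydroxyl and wedged between OMe and the C4 bromine, and the ring then carries three deactivating halogens, so with three equivalents of Br2 and no Lewis acid a fourth substitution should not compete. The hydroxyl is left free in this step because it is the stronger donor and fixes C2 and C4; HBr in acetic acid at room temperature should not cleave the methyl ether.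

Step 2
Reactants: 4 2,3,4-tribromo-6-methoxyphenol; 5 2-fluorobenzaldehyde
Product: 6 2-(2,3,4-tribromo-6-methoxyphenoxy)benzaldehyde
Conditions: K2CO3 (1.5 equiv), DMAc, 150 °C, N2
Reagents that add atoms: none
Why: Nucleophilic aromatic substitution (SNAr), in which the potassium phenoxide of 4 adds to the fluorine-bearing carbon of 5 to give an anionic sigma adduct stabilized by the ortho formyl group and fluoride then leaves, while the unactivated C–Br bonds and the methyl ether of 4 are inert to carbonate.

Step 3
Reactants: 6 2-(2,3,4-tribromo-6-methoxyphenoxy)benzaldehyde
Product: 8 2-(2,3,4-tribromo-6-methoxyphenoxy)phenol, via aryl formate 7 (not isolated)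
Conditions: mCPBA, CH2Cl2, 0 °C to rt; aqueous NaHCO3 wash; then K2CO3 (10 mol %), MeOH, rt
Reagents that add atoms: mCPBA (3-chloroperoxybenzoic acid), OOC(=O)c1cccc(Cl)c1
Why: Baeyer–Villiger oxidation of an ortho-aryloxybenzaldehyde (Dakin-type), in which the tetrahedral peracid adduct rearranges by migration of the aryl group, made electron-rich at the migrating carbon by the ortho ether oxygen, and base-catalysed methanolysis of the resulting formate then frees the phenol without touching the aryl bromides or the methyl ether.

Step 4
Reactants: 8 2-(2,3,4-tribromo-6-methoxyphenoxy)phenol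
Product: 10 2,4-dibromo-6-(2,3,4-tribromo-6-methoxyphenoxy)phenol, via para-monobromide 9 (not isolated)
Conditions: Br2 (2.0 equiv, added dropwise), AcOH, 15 °C to rt
Reagents that add atoms: bromine, BrBr
Why: Electrophilic aromatic bromination in which the free hydroxyl of ring B directs bromine first to its para carbon and then to its free ortho carbon, much faster than the weakly donating diaryl ether oxygen can direct to C3' or C5', while ring A, with three bromines and only the flanked C5–H left, should not react with exactly two equivalents.

Compound list
1 | guaiacol (2-methoxyphenol) | COc1ccccc1O | starting material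
2 | 4-bromo-2-methoxyphenol (4-bromoguaiacol) | COc1cc(Br)ccc1O | intermediate
3 | 2,4-dibromo-6-methoxyphenol (4,6-dibromoguaiacol) | COc1cc(Br)cc(Br)c1O | intermediate
4 | 2,3,4-tribromo-6-methoxyphenol | COc1cc(Br)c(Br)c(Br)c1O | intermediate
5 | 2-fluorobenzaldehyde | O=Cc1ccccc1F | starting material
6 | 2-(2,3,4-tribromo-6-methoxyphenoxy)benzaldehyde | COc1cc(Br)c(Br)c(Br)c1Oc1ccccc1C=O | intermediate
7 | 2-(2,3,4-tribromo-6-methoxyphenoxy)phenyl formate | COc1cc(Br)c(Br)c(Br)c1Oc1ccccc1OC=O | intermediate
8 | 2-(2,3,4-tribromo-6-methoxyphenoxy)phenol | COc1cc(Br)c(Br)c(Br)c1Oc1ccccc1O | intermediate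
9 | 4-bromo-2-(2,3,4-tribromo-6-methoxyphenoxy)phenol | COc1cc(Br)c(Br)c(Br)c1Oc1cc(Br)ccc1O | intermediate
10 | 2,4-dibromo-6-(2,3,4-tribromo-6-methoxyphenoxy)phenol | COc1cc(Br)c(Br)c(Br)c1Oc1cc(Br)cc(Br)c1O | target

Total step count: 4. Longest linear sequence: 4 steps (1 to 4 to 6 to 8 to 10).

Steps most likely to fail

Step 4 is judged the most dependable, since ortho/para bromination of a free phenol is fast and ring A is deactivated. The three weaker points are the following.

Risk in step 2: the phenoxide of 4 is flanked by bromine and methoxy and is weakly nucleophilic, and a formyl group activates the fluoride only moderately. The substitution may therefore stall, or the aldehyde may decompose at the temperature required. The fallback sets out from 4 and rejoins the route at 8, replacing steps 2 and 3. Compound 4 is arylated with the far more electrophilic 1-fluoro-2-nitrobenzene (O=[N+]([O-])c1ccccc1F; K2CO3, DMF, 80 °C) to give 1,2,3-tribromo-5-methoxy-4-(2-nitrophenoxy)benzene F1. Reduction with Fe and NH4Cl in aqueous ethanol at 80 °C, which leaves aryl bromides intact, gives 2-(2,3,4-tribromo-6-methoxyphenoxy)aniline F2. Diazotization with NaNO2 in H2SO4/AcOH/H2O at 0–5 °C gives 2-(2,3,4-tribromo-6-methoxyphenoxy)benzenediazonium hydrogensulfate F3. Without isolation this is hydroxylated with Cu2O in aqueous Cu(NO3)2 at room temperature to give 8.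

Risk in step 3: in the peracid adduct, hydride shift may outrun aryl migration, because the three bromines weaken the donor strength of the aryloxy oxygen. This would lead to the benzoic acid instead of the formate. The fallback sets out from 4 and rejoins the route at 8, removing the migrating hydrogen altogether. Compound 4 is arylated with 1-(2-fluorophenyl)ethanone (CC(=O)c1ccccc1F) under the conditions of step 2 to give 1-[2-(2,3,4-tribromo-6-methoxyphenoxy)phenyl]ethanone F4. Baeyer–Villiger oxidation of this methyl ketone (mCPBA, catalytic CF3CO2H, CH2Cl2), in which aryl migrates in preference to methyl, gives 2-(2,3,4-tribromo-6-methoxyphenoxy)phenyl acetate F5. Methanolysis with K2CO3 in MeOH gives 8.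

Risk in step 1: the third bromination is steered only by the methoxy group, so attack at C5 or a fourth bromination may erode the regiochemical purity of 4. The fallback sets out from 1 and rejoins the route at 4, placing the methoxy-directed bromine first. Acetylation of 1 (Ac2O, pyridine) gives 2-methoxyphenyl acetate F6. Bromination with NBS in MeCN, now controlled by the methoxy group because the acetoxy group is the weaker donor, gives 5-bromo-2-methoxyphenyl acetate F7. Methanolysis (K2CO3, MeOH) gives 5-bromo-2-methoxyphenol F8. Two equivalents of Br2 in AcOH then fill the para and ortho positions of the liberated hydroxyl, by way of 4,5-dibromo-2-methoxyphenol F9 (not isolated), and give 4.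

Further compounds
F1 | step 2 | 1,2,3-tribromo-5-methoxy-4-(2-nitrophenoxy)benzene | COc1cc(Br)c(Br)c(Br)c1Oc1ccccc1[N+](=O)[O-]
F2 | step 2 | 2-(2,3,4-tribromo-6-methoxyphenoxy)aniline | COc1cc(Br)c(Br)c(Br)c1Oc1ccccc1N
F3 | step 2 | 2-(2,3,4-tribromo-6-methoxyphenoxy)benzenediazonium hydrogensulfate | COc1cc(Br)c(Br)c(Br)c1Oc1ccccc1[N+]#N.OS(=O)(=O)[O-]
F4 | step 3 | 1-[2-(2,3,4-tribromo-6-methoxyphenoxy)phenyl]ethanone | COc1cc(Br)c(Br)c(Br)c1Oc1ccccc1C(C)=O
F5 | step 3 | 2-(2,3,4-tribromo-6-methoxyphenoxy)phenyl acetate | COc1cc(Br)c(Br)c(Br)c1Oc1ccccc1OC(C)=O
F6 | step 1 | 2-methoxyphenyl acetate | COc1ccccc1OC(C)=O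
F7 | step 1 | 5-bromo-2-methoxyphenyl acetate | COc1ccc(Br)cc1OC(C)=O
F8 | step 1 | 5-bromo-2-methoxyphenol | COc1ccc(Br)cc1O
F9 | step 1 | 4,5-dibromo-2-methoxyphenol | COc1cc(Br)c(Br)cc1O
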